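A direct plan would buy rings A and B together with the stereocentre: a commercial (R)-configured catecholamine would be converted into the bis-O-(1,1-dimethylallyl) Katritzky pyridinium salt A1, and a Claisen rearrangement would supply the C-tert-prenylated bromo-hydroxybenzaldehyde A2. A light-driven deaminative radical addition of A1 to the tosylhydrazone of A2 would forge C3–C4 and give bromo alcohol A3, CuI-catalysed O-arylation would close ring C at O1–C8a to give flavan bis(allyl ether) A4, and a double aromatic Claisen rearrangement of A4 would place both prenyl groups of ring B last.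
Its weakest steps would be:
- The photochemical three-component C3–C4 union: a reaction type without precedent, asked to work with a β-hydroxyalkyl radical, free phenols and four alkenes, after four steps that only prepare the partners and add little complexity.
- The ring closure by O-arylation: a secondary benzylic alkoxide would have to beat the free phenoxide of the same molecule at 80 °C beside two heat-labile tertiary allyl ethers, so the closure is left to chance.
- The final double Claisen rearrangement on the finished flavan: one allyl group must enter the crowded C2' next to C1', loss of isoprene and chroman formation compete, and the ionisable 4'-oxybenzylic ether at C2 is heated. It is the step one would least like to run on late material.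

**Plan of the new route**
The hardest feature is ring B, a pentasubstituted catechol whose two C-prenyl groups flank the oxygens and whose C1' carries an ionisable ether stereocentre; the plan therefore builds ring B instead of decorating it.
Cuts: O1–C2 (stereospecific etherification); then ring B across C1'–C2' and C5'–C6' into a terminal ynone (C2 carbonyl, C1', C6'–H) and a symmetric 2,3-bis(silyloxy)diene (C2'–C5' with both prenyl groups, O3' and O4'); then the ynone to a ring A Weinreb amide, which comes from a 4-bromoresorcinol/acrylic acid lactone.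
This is possible because in ring B the sequence C2'(prenyl)–C3'(O)–C4'(O)–C5'(prenyl) is symmetric and C6' bears only hydrogen, so a symmetric diene and a terminal ynone can give only one ring.
Ring order: ring A is bought; the six atoms of ring C are first held as a lactone (steps 1–3) and opened; ring B is then made de novo (step 8); ring C closes last at O1–C2 (step 10).
No radical coupling, no O-arylation and no allyl aryl ether or Claisen rearrangement occur: all three C5 groups are carbon-bound from the moment they enter, and the stereocentre is set by a catalyst on a ketone and inverted once.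

Key step: step 8

Remark: atoms are numbered as in the flavan throughout (O1, C2–C4, C4a–C8a, C1'–C6'); TBS = tert-butyldimethylsilyl, TES = triethylsilyl; 1, 8, 9 and the named reagents are assumed to be commercial.

Step 1
Reactants: 1 4-bromoresorcinol (4-bromobenzene-1,3-diol)
Product: 2 6-bromo-7-hydroxy-3,4-dihydro-2H-chromen-2-one
Conditions: acrylic acid (1.5 equiv), Amberlyst-15, toluene, reflux, Dean–Stark, 16 h
Reagents that add atoms: acrylic acid, C=CC(=O)O
Why: Acid-mediated Friedel–Crafts conjugate addition and lactonisation of a resorcinol with acrylic acid; the only activated and unhindered carbon of 1 (para to one hydroxyl, ortho to the other) becomes C4a, and the lactone that forms distinguishes the future O1 from the free O7.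

Step 2
Reactants: 2 6-bromo-7-hydroxy-3,4-dihydro-2H-chromen-2-one
Product: 3 6-bromo-7-[(tert-butyldimethylsilyl)oxy]-3,4-dihydro-2H-chromen-2-one
Conditions: TBSCl (1.2 equiv), imidazole (2.5 equiv), DMF, 0 °C to rt
Reagents that add atoms: tert-butyldimethylsilyl chloride, CC(C)(C)[Si](C)(C)Cl
Why: Standard silylation of the only free phenol, which the aryl lactone tolerates.

Step 3
Reactants: 3 6-bromo-7-[(tert-butyldimethylsilyl)oxy]-3,4-dihydro-2H-chromen-2-one
Product: 4 7-[(tert-butyldimethylsilyl)oxy]-6-(2-methylbut-3-en-2-yl)-3,4-dihydro-2H-chromen-2-one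
Conditions: prenylB(pin) (1.5 equiv), Pd(OAc)2 (3 mol %), t-BuXPhos (6 mol %), K3PO4 (3 equiv), THF/H2O (10:1), 40 °C; AcOH work-up
Reagents that add atoms: 4,4,5,5-tetramethyl-2-(3-methylbut-2-en-1-yl)-1,3,2-dioxaborolane, CC(C)=CCB1OC(C)(C)C(C)(C)O1
Why: Ligand-controlled γ-selective Suzuki–Miyaura coupling of a 3,3-disubstituted allylboronate, in which SE2' transmetalation puts palladium on the tertiary carbon and reductive elimination outruns allyl isomerisation, so the 1,1-dimethylallyl group enters at C6 as a C–C bond; any lactone opened by the base re-closes on acidic work-up.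

Step 4
Reactants: 4 7-[(tert-butyldimethylsilyl)oxy]-6-(2-methylbut-3-en-2-yl)-3,4-dihydro-2H-chromen-2-one
Product: 6 3-{4-[(tert-butyldimethylsilyl)oxy]-5-(2-methylbut-3-en-2-yl)-2-[(triethylsilyl)oxy]phenyl}-N-methoxy-N-methylpropanamide, via phenol amide 5 (not isolated)
Conditions: MeNH(OMe)·HCl (2 equiv), i-PrMgCl (4 equiv), THF, −20 °C; aqueous work-up; then TESCl (1.5 equiv), imidazole (3 equiv), DMF, 0 °C
Reagents that add atoms: N,O-dimethylhydroxylamine hydrochloride, CNOC.Cl; chlorotriethylsilane, CC[Si](CC)(CC)Cl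
Why: Aminolysis of the aryl lactone by the chloromagnesium amide gives the Weinreb amide and frees only the O1 phenol, which is capped at once (to prevent relactonisation) as a triethylsilyl ether that is more base-labile than the hindered TBS ether at O7.

Step 5
Reactants: 6 3-{4-[(tert-butyldimethylsilyl)oxy]-5-(2-methylbut-3-en-2-yl)-2-[(triethylsilyl)oxy]phenyl}-N-methoxy-N-methylpropanamide
Product: 7 5-{4-[(tert-butyldimethylsilyl)oxy]-5-(2-methylbut-3-en-2-yl)-2-[(triethylsilyl)oxy]phenyl}pent-1-yn-3-one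
Conditions: HC≡CMgBr (2.5 equiv), THF, 0 °C; inverse quench into cold aq NaHSO4
Reagents that add atoms: ethynylmagnesium bromide, C#C[Mg]Br
Why: Weinreb ketone synthesis, in which the chelated tetrahedral intermediate prevents over-addition and the acidic quench prevents conjugate addition of the released amine to the terminal ynone; the new carbonyl carbon is C2 and the alkyne carbons are C1' and C6'.

Step 6
Reactants: 8 5-bromo-2-methylpent-2-ene; 9 N,N'-dimethoxy-N,N'-dimethyloxalamide
Product: 11 2,11-dimethyldodeca-2,10-diene-6,7-dione, via Grignard reagent 10 (not isolated)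
Conditions: 8 (2.3 equiv), Mg turnings (2.8 equiv), THF, rt to 40 °C; then 9 (1.0 equiv), THF, −20 °C to 0 °C; aq NH4Cl
Reagents that add atoms: 5-bromo-2-methylpent-2-ene (second equivalent of 8 as Grignard reagent 10), CC(C)=CCCBr
Why: Twofold acyl substitution on the bis-Weinreb amide of oxalic acid, in which two molecules of Grignard reagent 10 add, one to each amide carbonyl, and the chelated adducts stop at the ketone stage until the quench, gives the symmetric 1,2-diketone that holds C2'–C5' with both prenyl groups.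

Step 7
Reactants: 11 2,11-dimethyldodeca-2,10-diene-6,7-dione
Product: 12 (5Z,7Z)-6,7-bis[(tert-butyldimethylsilyl)oxy]-2,11-dimethyldodeca-2,5,7,10-tetraene
Conditions: TBSOTf (2.3 equiv), Et3N (3.5 equiv), CH2Cl2, 0 °C to rt; filtration through basic alumina
Reagents that add atoms: tert-butyldimethylsilyl trifluoromethanesulfonate, CC(C)(C)[Si](C)(C)OS(=O)(=O)C(F)(F)F
Why: Soft double enolisation and O-silylation of a 1,2-diketone gives the 2,3-bis(silyloxy)-1,3-diene, and the favoured Z enol ether geometry puts each prenyl-bearing CH2 cis to its own silyloxy group and therefore on the outside of the s-cis diene.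

Step 8
Reactants: 7 5-{4-[(tert-butyldimethylsilyl)oxy]-5-(2-methylbut-3-en-2-yl)-2-[(triethylsilyl)oxy]phenyl}pent-1-yn-3-one; 12 (5Z,7Z)-6,7-bis[(tert-butyldimethylsilyl)oxy]-2,11-dimethyldodeca-2,5,7,10-tetraene
Product: 14 1-{3,4-bis[(tert-butyldimethylsilyl)oxy]-2,5-bis(3-methylbut-2-en-1-yl)phenyl}-3-{4-[(tert-butyldimethylsilyl)oxy]-5-(2-methylbut-3-en-2-yl)-2-[(triethylsilyl)oxy]phenyl}propan-1-one, via cyclohexadiene adduct 13 (not isolated)
Conditions: 12 (1.1 equiv), BHT (cat.), toluene (1 M), 90 °C, 24 h; then DDQ (1.2 equiv), NaHCO3, toluene, 0 °C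
Reagents that add atoms: none
Why: Normal-demand Diels–Alder reaction: the s-cis (5Z,7Z)-diene 12, its HOMO raised by two silyloxy and two alkyl groups, adds across the carbonyl-activated triple bond of 7 and forms C1'–C2' and C5'–C6' in one intermolecular [4+2] event to give the 1,4-cyclohexadiene 13; DDQ then abstracts hydride from one of the two doubly allylic ring CH groups and loss of a proton aromatises ring B. The closest known reaction type is the cycloaddition of 2,3-bis(trialkylsilyloxy)buta-1,3-dienes with acetylenic esters and ketones followed by dehydrogenation to catechol disilyl ethers. Ring B is closed by [4+2] cycloaddition and fixed by oxidation; the two sp3 carbons of 13 are transient and no stereocentre is created. Regioselectivity, the usual weakness of a Diels–Alder benzannulation, is not needed because the diene is symmetric end to end, and the one geometric demand, that both prenyl-bearing termini point outwards, is met by the Z,Z enol ether geometry. Chemoselectivity rests on 7 holding the only electron-poor π bond and 12 the only conjugated diene (the three isolated alkenes are unactivated), and on a slight excess of DDQ at 0 °C so that the C4 benzylic position and the aryl silyl ethers survive.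

Step 9
Reactants: 14 1-{3,4-bis[(tert-butyldimethylsilyl)oxy]-2,5-bis(3-methylbut-2-en-1-yl)phenyl}-3-{4-[(tert-butyldimethylsilyl)oxy]-5-(2-methylbut-3-en-2-yl)-2-[(triethylsilyl)oxy]phenyl}propan-1-one
Product: 16 2-[(3R)-3-{3,4-bis[(tert-butyldimethylsilyl)oxy]-2,5-bis(3-methylbut-2-en-1-yl)phenyl}-3-hydroxypropyl]-5-[(tert-butyldimethylsilyl)oxy]-4-(2-methylbut-3-en-2-yl)phenol, via silyl ether carbinol 15 (not isolated)
Conditions: RuCl(p-cymene)[(R,R)-TsDPEN] (2 mol %), HCO2H/Et3N (5:2), DMF, 40 °C; then K2CO3 (0.5 equiv), MeOH, 0 °C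
Reagents that add atoms: none
Why: Noyori asymmetric transfer hydrogenation of an aryl alkyl ketone, in which the CH/π contact between the catalyst arene and ring B fixes the hydride face so that the (R,R)-ligand gives the (R)-carbinol while alkenes and aryl silyl ethers are untouched; the unhindered triethylsilyl aryl ether is then methanolysed selectively beside the three flanked TBS ethers.

Step 10
Reactants: 16 2-[(3R)-3-{3,4-bis[(tert-butyldimethylsilyl)oxy]-2,5-bis(3-methylbut-2-en-1-yl)phenyl}-3-hydroxypropyl]-5-[(tert-butyldimethylsilyl)oxy]-4-(2-methylbut-3-en-2-yl)phenol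
Product: 17 (2S)-2-{3,4-bis[(tert-butyldimethylsilyl)oxy]-2,5-bis(3-methylbut-2-en-1-yl)phenyl}-7-[(tert-butyldimethylsilyl)oxy]-6-(2-methylbut-3-en-2-yl)-3,4-dihydro-2H-chromene
Conditions: PPh3 (1.5 equiv), DIAD (1.5 equiv), THF (0.02 M), 0 °C
Reagents that add atoms: none
Why: Intramolecular Mitsunobu etherification (6-exo-tet), in which the only free phenol displaces the oxyphosphonium group at C2 with inversion, so the (R)-carbinol gives the (2S)-flavan and ring C closes at O1–C2 without acid or base.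

Step 11
Reactants: 17 (2S)-2-{3,4-bis[(tert-butyldimethylsilyl)oxy]-2,5-bis(3-methylbut-2-en-1-yl)phenyl}-7-[(tert-butyldimethylsilyl)oxy]-6-(2-methylbut-3-en-2-yl)-3,4-dihydro-2H-chromene
Product: 18 (2S)-2-[3,4-dihydroxy-2,5-bis(3-methylbut-2-en-1-yl)phenyl]-6-(2-methylbut-3-en-2-yl)-3,4-dihydro-2H-chromen-7-ol
Conditions: TBAF (3.6 equiv), AcOH (3.6 equiv), THF, 0 °C, Ar
Reagents that add atoms: none
Why: Buffered fluoride cleavage of three aryl silyl ethers; the near-neutral medium avoids phenoxide-triggered quinone-methide opening of ring C (which would racemise C2) and acid-induced cyclisation of the ortho-prenyl phenols.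

**Compound list**
1 | 4-bromoresorcinol (4-bromobenzene-1,3-diol) | Oc1ccc(Br)c(O)c1 | starting material
2 | 6-bromo-7-hydroxy-3,4-dihydro-2H-chromen-2-one | O=C1CCc2cc(Br)c(O)cc2O1 | intermediate
3 | 6-bromo-7-[(tert-butyldimethylsilyl)oxy]-3,4-dihydro-2H-chromen-2-one | O=C1CCc2cc(Br)c(O[Si](C)(C)C(C)(C)C)cc2O1 | intermediate
4 | 7-[(tert-butyldimethylsilyl)oxy]-6-(2-methylbut-3-en-2-yl)-3,4-dihydro-2H-chromen-2-one | O=C1CCc2cc(C(C)(C)C=C)c(O[Si](C)(C)C(C)(C)C)cc2O1 | intermediate
5 | 3-{4-[(tert-butyldimethylsilyl)oxy]-2-hydroxy-5-(2-methylbut-3-en-2-yl)phenyl}-N-methoxy-N-methylpropanamide | CON(C)C(=O)CCc1cc(C(C)(C)C=C)c(O[Si](C)(C)C(C)(C)C)cc1O | intermediate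
6 | 3-{4-[(tert-butyldimethylsilyl)oxy]-5-(2-methylbut-3-en-2-yl)-2-[(triethylsilyl)oxy]phenyl}-N-methoxy-N-methylpropanamide | CON(C)C(=O)CCc1cc(C(C)(C)C=C)c(O[Si](C)(C)C(C)(C)C)cc1O[Si](CC)(CC)CC | intermediate
7 | 5-{4-[(tert-butyldimethylsilyl)oxy]-5-(2-methylbut-3-en-2-yl)-2-[(triethylsilyl)oxy]phenyl}pent-1-yn-3-one | C#CC(=O)CCc1cc(C(C)(C)C=C)c(O[Si](C)(C)C(C)(C)C)cc1O[Si](CC)(CC)CC | intermediate
8 | 5-bromo-2-methylpent-2-ene | CC(C)=CCCBr | starting material
9 | N,N'-dimethoxy-N,N'-dimethyloxalamide | CON(C)C(=O)C(=O)N(C)OC | starting material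
10 | (4-methylpent-3-en-1-yl)magnesium bromide | CC(C)=CCC[Mg]Br | intermediate
11 | 2,11-dimethyldodeca-2,10-diene-6,7-dione | CC(C)=CCCC(=O)C(=O)CCC=C(C)C | intermediate
12 | (5Z,7Z)-6,7-bis[(tert-butyldimethylsilyl)oxy]-2,11-dimethyldodeca-2,5,7,10-tetraene | CC(C)=CC/C=C(O[Si](C)(C)C(C)(C)C)/C(O[Si](C)(C)C(C)(C)C)=C/CC=C(C)C | intermediate
13 | 1-{4,5-bis[(tert-butyldimethylsilyl)oxy]-3,6-bis(3-methylbut-2-en-1-yl)cyclohexa-1,4-dien-1-yl}-3-{4-[(tert-butyldimethylsilyl)oxy]-5-(2-methylbut-3-en-2-yl)-2-[(triethylsilyl)oxy]phenyl}propan-1-one (ring CH centres transient, configuration not defined) | O=C(CCc1cc(C(C)(C)C=C)c(O[Si](C)(C)C(C)(C)C)cc1O[Si](CC)(CC)CC)C1=CC(CC=C(C)C)C(O[Si](C)(C)C(C)(C)C)=C(O[Si](C)(C)C(C)(C)C)C1CC=C(C)C | intermediate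
14 | 1-{3,4-bis[(tert-butyldimethylsilyl)oxy]-2,5-bis(3-methylbut-2-en-1-yl)phenyl}-3-{4-[(tert-butyldimethylsilyl)oxy]-5-(2-methylbut-3-en-2-yl)-2-[(triethylsilyl)oxy]phenyl}propan-1-one | O=C(CCc1cc(C(C)(C)C=C)c(O[Si](C)(C)C(C)(C)C)cc1O[Si](CC)(CC)CC)c1cc(CC=C(C)C)c(O[Si](C)(C)C(C)(C)C)c(O[Si](C)(C)C(C)(C)C)c1CC=C(C)C | intermediate
15 | (1R)-1-{3,4-bis[(tert-butyldimethylsilyl)oxy]-2,5-bis(3-methylbut-2-en-1-yl)phenyl}-3-{4-[(tert-butyldimethylsilyl)oxy]-5-(2-methylbut-3-en-2-yl)-2-[(triethylsilyl)oxy]phenyl}propan-1-ol | O[C@@H](c1cc(CC=C(C)C)c(O[Si](C)(C)C(C)(C)C)c(O[Si](C)(C)C(C)(C)C)c1CC=C(C)C)CCc1cc(C(C)(C)C=C)c(O[Si](C)(C)C(C)(C)C)cc1O[Si](CC)(CC)CC | intermediate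
16 | 2-[(3R)-3-{3,4-bis[(tert-butyldimethylsilyl)oxy]-2,5-bis(3-methylbut-2-en-1-yl)phenyl}-3-hydroxypropyl]-5-[(tert-butyldimethylsilyl)oxy]-4-(2-methylbut-3-en-2-yl)phenol | O[C@@H](c1cc(CC=C(C)C)c(O[Si](C)(C)C(C)(C)C)c(O[Si](C)(C)C(C)(C)C)c1CC=C(C)C)CCc1cc(C(C)(C)C=C)c(O[Si](C)(C)C(C)(C)C)cc1O | intermediate
17 | (2S)-2-{3,4-bis[(tert-butyldimethylsilyl)oxy]-2,5-bis(3-methylbut-2-en-1-yl)phenyl}-7-[(tert-butyldimethylsilyl)oxy]-6-(2-methylbut-3-en-2-yl)-3,4-dihydro-2H-chromene | C=CC(C)(C)c1cc2c(cc1O[Si](C)(C)C(C)(C)C)O[C@H](c1cc(CC=C(C)C)c(O[Si](C)(C)C(C)(C)C)c(O[Si](C)(C)C(C)(C)C)c1CC=C(C)C)CC2 | intermediate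
18 | (2S)-2-[3,4-dihydroxy-2,5-bis(3-methylbut-2-en-1-yl)phenyl]-6-(2-methylbut-3-en-2-yl)-3,4-dihydro-2H-chromen-7-ol | C=CC(C)(C)c1cc2c(cc1O)O[C@H](c1cc(CC=C(C)C)c(O)c(O)c1CC=C(C)C)CC2 | target

**Step count**
Total: 11 steps. Longest linear sequence: 9 steps (steps 1–5 and 8–11); steps 6–7 form the two-step diene branch.

**Steps most likely to fail**

Step 8 (Diels–Alder benzannulation). The cycloaddition may be too slow for the heat-sensitive terminal ynone, because two silyloxy groups and two terminal alkyl groups crowd the s-cis diene. The dehydrogenation may also be accompanied by desilylation or benzylic oxidation. The fallback sets out from Weinreb amide 6 and takes ring B from a preformed arene. Commercial 3,6-dibromocatechol is silylated (TBSCl, imidazole, DMF) to 1,4-dibromo-2,3-bis[(tert-butyldimethylsilyl)oxy]benzene F1. This is deprotonated ortho to bromine with LiN(i-Pr)2 in THF at −78 °C to [2,5-dibromo-3,4-bis(tert-butyldimethylsilyloxy)phenyl]lithium F2. Addition of F2 to 6 gives the dibromo ketone 1-{2,5-dibromo-3,4-bis[(tert-butyldimethylsilyl)oxy]phenyl}-3-{4-[(tert-butyldimethylsilyl)oxy]-5-(2-methylbut-3-en-2-yl)-2-[(triethylsilyl)oxy]phenyl}propan-1-one F3. A twofold Stille coupling with tributyl(3-methylbut-2-en-1-yl)stannane (Pd(PPh3)4, CsF, DMF, 80 °C) introduces both linear prenyl groups and comes back to the route at ketone 14.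

Step 3 (γ-selective allyl–aryl coupling). At the hindered position ortho to the silyloxy group, the tertiary allylpalladium species may isomerise before reductive elimination, which would erode the branched-to-linear selectivity. Protodebromination and lactone hydrolysis may also compete. The fallback sets out from bromide 3 and builds the 1,1-dimethylallyl group through a carbonyl. Palladium-catalysed α-arylation of isobutyraldehyde ([Pd(allyl)Cl]2, dppf, Cs2CO3, dioxane, 80 °C) gives the quaternary aldehyde 2-{7-[(tert-butyldimethylsilyl)oxy]-2-oxo-3,4-dihydro-2H-chromen-6-yl}-2-methylpropanal F4. Takai–Lombardo methylenation (Zn, CH2I2, TiCl4, THF, 0 °C), which leaves the lactone alone, comes back to the route at 4.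

Step 10 (Mitsunobu ring closure). The electron-rich benzylic oxyphosphonium intermediate may ionise in part, which would erode the enantiomeric purity, or the incipient cation may be captured by the ortho prenyl alkene. The fallback sets out from ynone 7 and makes the O1–C2 bond before ring B exists. Transfer hydrogenation of the ynone (RuCl(p-cymene)[(R,R)-TsDPEN], KOH cat., i-PrOH, rt) gives (3R)-5-{4-[(tert-butyldimethylsilyl)oxy]-5-(2-methylbut-3-en-2-yl)-2-[(triethylsilyl)oxy]phenyl}pent-1-yn-3-ol F5. Methanolysis (K2CO3, MeOH, 0 °C) gives 5-[(tert-butyldimethylsilyl)oxy]-2-[(3R)-3-hydroxypent-4-yn-1-yl]-4-(2-methylbut-3-en-2-yl)phenol F6. Mitsunobu cyclisation at the non-ionisable propargylic carbinol (PPh3, DIAD, THF, 0 °C) gives, with inversion, tert-butyl{[(2S)-2-ethynyl-6-(2-methylbut-3-en-2-yl)-3,4-dihydro-2H-chromen-7-yl]oxy}dimethylsilane F7. A cobalt-catalysed neutral [4+2] cycloaddition of the unactivated alkyne with diene 12 (CoBr2(dppe), Zn, ZnI2, CH2Cl2, rt) gives the cyclohexa-1,4-diene adduct (2S)-2-{4,5-bis[(tert-butyldimethylsilyl)oxy]-3,6-bis(3-methylbut-2-en-1-yl)cyclohexa-1,4-dien-1-yl}-7-[(tert-butyldimethylsilyl)oxy]-6-(2-methylbut-3-en-2-yl)-3,4-dihydro-2H-chromene F8. DDQ aromatisation of F8 comes back to the route at 17.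

**Further compounds**
F1 | step 8 | 1,4-dibromo-2,3-bis[(tert-butyldimethylsilyl)oxy]benzene | Brc1ccc(Br)c(O[Si](C)(C)C(C)(C)C)c1O[Si](C)(C)C(C)(C)C
F2 | step 8 | [2,5-dibromo-3,4-bis(tert-butyldimethylsilyloxy)phenyl]lithium | [Li]c1cc(Br)c(O[Si](C)(C)C(C)(C)C)c(O[Si](C)(C)C(C)(C)C)c1Br
F3 | step 8 | 1-{2,5-dibromo-3,4-bis[(tert-butyldimethylsilyl)oxy]phenyl}-3-{4-[(tert-butyldimethylsilyl)oxy]-5-(2-methylbut-3-en-2-yl)-2-[(triethylsilyl)oxy]phenyl}propan-1-one | O=C(CCc1cc(C(C)(C)C=C)c(O[Si](C)(C)C(C)(C)C)cc1O[Si](CC)(CC)CC)c1cc(Br)c(O[Si](C)(C)C(C)(C)C)c(O[Si](C)(C)C(C)(C)C)c1Br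
F4 | step 3 | 2-{7-[(tert-butyldimethylsilyl)oxy]-2-oxo-3,4-dihydro-2H-chromen-6-yl}-2-methylpropanal | O=CC(C)(C)c1cc2CCC(=O)Oc2cc1O[Si](C)(C)C(C)(C)C
F5 | step 10 | (3R)-5-{4-[(tert-butyldimethylsilyl)oxy]-5-(2-methylbut-3-en-2-yl)-2-[(triethylsilyl)oxy]phenyl}pent-1-yn-3-ol | O[C@@H](C#C)CCc1cc(C(C)(C)C=C)c(O[Si](C)(C)C(C)(C)C)cc1O[Si](CC)(CC)CC
F6 | step 10 | 5-[(tert-butyldimethylsilyl)oxy]-2-[(3R)-3-hydroxypent-4-yn-1-yl]-4-(2-methylbut-3-en-2-yl)phenol | O[C@@H](C#C)CCc1cc(C(C)(C)C=C)c(O[Si](C)(C)C(C)(C)C)cc1O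
F7 | step 10 | tert-butyl{[(2S)-2-ethynyl-6-(2-methylbut-3-en-2-yl)-3,4-dihydro-2H-chromen-7-yl]oxy}dimethylsilane | C=CC(C)(C)c1cc2c(cc1O[Si](C)(C)C(C)(C)C)O[C@H](C#C)CC2
F8 | step 10 | (2S)-2-{4,5-bis[(tert-butyldimethylsilyl)oxy]-3,6-bis(3-methylbut-2-en-1-yl)cyclohexa-1,4-dien-1-yl}-7-[(tert-butyldimethylsilyl)oxy]-6-(2-methylbut-3-en-2-yl)-3,4-dihydro-2H-chromene | C=CC(C)(C)c1cc2c(cc1O[Si](C)(C)C(C)(C)C)O[C@H](C1=CC(CC=C(C)C)C(O[Si](C)(C)C(C)(C)C)=C(O[Si](C)(C)C(C)(C)C)C1CC=C(C)C)CC2
A1 | direct plan | 1-[(2R)-2-[3,4-bis(2-methylbut-3-en-2-yloxy)phenyl]-2-hydroxyethyl]-2,4,6-triphenylpyridin-1-ium tetrafluoroborate | O[C@H](c1ccc(OC(C)(C)C=C)c(OC(C)(C)C=C)c1)C[n+]2c(-c3ccccc3)cc(-c4ccccc4)cc2-c5ccccc5.F[B-](F)(F)F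
A2 | direct plan | 2-bromo-4-hydroxy-5-(2-methylbut-3-en-2-yl)benzaldehyde | O=Cc1cc(C(C)(C)C=C)c(O)cc1Br
A3 | direct plan | (1S)-1-[3,4-bis(2-methylbut-3-en-2-yloxy)phenyl]-3-[2-bromo-4-hydroxy-5-(2-methylbut-3-en-2-yl)phenyl]propan-1-ol | O[C@H](c1ccc(OC(C)(C)C=C)c(OC(C)(C)C=C)c1)CCc1cc(C(C)(C)C=C)c(O)cc1Br
A4 | direct plan | (2S)-2-[3,4-bis(2-methylbut-3-en-2-yloxy)phenyl]-6-(2-methylbut-3-en-2-yl)-3,4-dihydro-2H-chromen-7-ol | C=CC(C)(C)c1cc2c(cc1O)O[C@H](c1ccc(OC(C)(C)C=C)c(OC(C)(C)C=C)c1)CC2
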